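**Plan**
- Ring B of the target (C5, C6, C8, C9, C10) is a cyclopentane carrying one exocyclic carboxyl carbon, C7, on C6. A cyclohexanone that expels its carbonyl carbon leaves exactly this, so the C5–C6 bond is cut back to a 7-diazo-6-oxo-ent-kauranoid 19,20-lactone.
- Further cuts, in order: the C20–O lactone bond (back to a C19 primary amide and the C20 methyl group), the C6 oxygen (back to C6–H through a 19,6-lactone), the C2 oxygen (back to a Δ2 alkene made from the C19 acid), and the C16 methylene (parked as the 17-nor ketone).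
- Forward: commercial steviol already has rings A–D. The order is norketone, ring A oxygen, C6 oxygen, amide, δ-lactone, 6-ketone, methylene, diazo ketone, contraction of ring B, deprotection.
- Stereochemistry: C4, C5, C8, C9, C10 and C13 come from steviol. C2 is set by hydroboration on the face away from C19 and C20. C5 migrates with retention. C6 is set by base equilibration of the ester.

Key step: step 15

Remark: α means the face of C19 and C20 and β the opposite face (trivial gibberellin usage, not ent-descriptors); ent-kaurane numbering is used through step 14 and gibberellane numbering from step 15, where "19,20-olid-7-oic acid" denotes the δ-lactone from the C19 carboxyl to the oxygen on C20 together with the C7 carboxyl on C6β; the C16 carbinol configuration in 8–17 and the spiro centre of 2 are left open because both are erased later.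

**Route**

Step 1
Reactants: 1 steviol
Product: 3 13-hydroxy-16-oxo-17-norkauran-19-oic acid (steviol norketone), via ozonide 2 (not isolated)
Conditions: O3, CH2Cl2, −78 °C; then Me2S, −78 °C → rt
Reagents that add atoms: ozone, [O-][O+]=O
Why: Ozonolysis of the 1,1-disubstituted alkene (Criegee mechanism, reductive work-up) removes C17 as formaldehyde and parks the methylene as a ketone, which keeps it out of the palladium, borane, iron-oxo and iodine steps that an exocyclic alkene would not survive.

Step 2
Reactants: 3 steviol norketone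
Product: 5 13-(tert-butyldimethylsilyloxy)-16-oxo-17-norkauran-19-oic acid, via bis-silyl compound 4 (not isolated)
Conditions: TBSOTf, 2,6-lutidine, CH2Cl2, 0 °C → rt; then AcOH–THF–H2O, rt
Reagents that add atoms: tert-butyldimethylsilyl triflate, CC(C)(C)[Si](C)(C)OS(=O)(=O)C(F)(F)F
Why: Silyl triflate silylation of the tertiary α-ketol hydroxyl blocks α-ketol rearrangement and gives an ether with no α-C–H for the later C–H oxidations, while the silyl ester formed alongside is hydrolysed in the mildly acidic second stage.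

Step 3
Reactants: 5 13-silyloxy norketone acid
Product: 6 13-(tert-butyldimethylsilyloxy)-16-oxo-17-norkaur-2-en-19-oic acid
Conditions: Pd(OAc)2 (10 mol %), bidentate pyridine–pyridone ligand (12 mol %), Ag2CO3, (CF3)2CHOH, 100 °C
Reagents that add atoms: none
Why: Carboxylate-directed palladation of the β-methylene C3–H through a five-membered palladacycle and β-hydride elimination from C2 (palladium-catalysed β,γ-dehydrogenation of α-quaternary acids) can only give the C2=C3 alkene, because palladation of the C18 methyl group has no β-hydrogen to lose and is reversible.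

Step 4
Reactants: 6 Δ2 acid
Product: 7 benzyl 13-(tert-butyldimethylsilyloxy)-16-oxo-17-norkaur-2-en-19-oate
Conditions: BnBr, K2CO3, DMF, rt
Reagents that add atoms: benzyl bromide, BrCc1ccccc1
Why: SN2 O-alkylation of the hindered carboxylate masks the acid against borane with a group that is later removed by hydrogenolysis and not by hydrolysis at the neopentyl carbonyl.

Step 5
Reactants: 7 benzyl ester
Product: 9 benzyl 2β,16ξ-dihydroxy-13-(tert-butyldimethylsilyloxy)-17-norkauran-19-oate, via alkylborane 8 (not isolated)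
Conditions: BH3·THF, THF, 0 °C → rt; then NaOH, H2O2, 0 °C
Reagents that add atoms: hydrogen peroxide, OO
Why: In this Brown hydroboration–oxidation boron adds to C2, away from quaternary C4, from the β face opposite the axial C19 ester and C20 methyl, and oxidation with retention sets the equatorial 2β-hydroxyl, while the C16 ketone is reduced in the same flask to a carbinol whose configuration does not matter.

Step 6
Reactants: 9 diol benzyl ester
Product: 10 benzyl 2β,16ξ-diacetoxy-13-(tert-butyldimethylsilyloxy)-17-norkauran-19-oate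
Conditions: Ac2O, pyridine, DMAP (cat.), CH2Cl2, rt
Reagents that add atoms: acetic anhydride, CC(=O)OC(C)=O
Why: DMAP-catalysed acylation of both secondary hydroxyls gives acetates whose geminal C2–H and C16–H bonds are electron-poor and therefore spared by the iron oxidant of step 8.

Step 7
Reactants: 10 diacetate benzyl ester
Product: 11 2β,16ξ-diacetoxy-13-(tert-butyldimethylsilyloxy)-17-norkauran-19-oic acid
Conditions: H2 (1 atm), Pd/C, EtOAc, rt
Reagents that add atoms: none
Why: Hydrogenolysis of the benzyl ester frees the C19 acid under neutral conditions, and no alkene or other reducible group is left in the molecule at this stage.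

Step 8
Reactants: 11 diacetate acid
Product: 12 2β,16ξ-diacetoxy-13-(tert-butyldimethylsilyloxy)-17-norkauran-19,6α-olide
Conditions: Fe(S,S-PDP)(MeCN)2(SbF6)2 (3 × 5 mol %), H2O2 (50% aq., in portions), MeCN, rt
Reagents that add atoms: hydrogen peroxide, OO
Why: In this carboxylate-directed non-haem iron C–H hydroxylation–lactonisation the iron-bound C19 carboxylate delivers the oxo to the syn-axial γ-hydrogen at C6 (C2–H, the other syn-axial γ-hydrogen, is switched off by its acetate), so the γ-lactone oxygen is set on the α face by the tether.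

Step 9
Reactants: 12 19,6α-lactone
Product: 13 2β,6α,16ξ-trihydroxy-13-(tert-butyldimethylsilyloxy)-17-norkauran-19-amide
Conditions: Me3Al, NH4Cl, toluene, 0 → 60 °C; aq. potassium sodium tartrate work-up
Reagents that add atoms: ammonium chloride, [NH4+].[Cl-]
Why: Aluminium amide aminolysis (Weinreb type) opens the neopentyl γ-lactone to the primary amide, the one C19 derivative that does not close back onto the 6α-hydroxyl under neutral conditions, and the two acetates are cleaved as acetamide on the way.

Step 10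
Reactants: 13 triol amide
Product: 15 2β-acetoxy-6α,16ξ-bis(triethylsilyloxy)-13-(tert-butyldimethylsilyloxy)-17-norkauran-19-amide, via 2-monoacetate 14 (not isolated)
Conditions: Ac2O (1.1 equiv), pyridine, CH2Cl2, 0 °C; then Et3SiOTf, 2,6-lutidine, −20 → 0 °C
Reagents that add atoms: acetic anhydride, CC(=O)OC(C)=O; triethylsilyl triflate, CC[Si](CC)(CC)OS(=O)(=O)C(F)(F)F
Why: Rate-controlled acylation takes only the unhindered equatorial 2β-hydroxyl and the silyl triflate then caps the hindered 6α- and 16-hydroxyls, so that the radical step meets an electron-poor C2–H, no axial C6–H and no free hydroxyl.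

Step 11
Reactants: 15 protected amide
Product: 17 2β-acetoxy-6α,16ξ-bis(triethylsilyloxy)-13-(tert-butyldimethylsilyloxy)-17-norkauran-19,20-olide, via iminolactone 16 (not isolated)
Conditions: PhI(OAc)2, I2, CH2Cl2, visible light, rt; then aq. NaOAc–AcOH (pH 5), THF, 0 °C → rt
Reagents that add atoms: water, O
Why: In this Barton amide lactonisation under Suárez conditions the amidyl radical from the N-iodoamide, denied C6α–H and pushed away from C6 by the silyloxy group, abstracts hydrogen from the 1,3-diaxial C20 methyl group (1,6-shift), the C20 iodide closes through the amide oxygen to the six-membered imidate, and mild hydrolysis gives the δ-lactone.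

Step 12
Reactants: 17 bis-silyl 19,20-lactone
Product: 18 2β-acetoxy-6,16-dioxo-13-(tert-butyldimethylsilyloxy)-17-norkauran-19,20-olide
Conditions: IBX, DMSO, 45 °C
Reagents that add atoms: none
Why: IBX in DMSO cleaves triethylsilyl ethers and oxidises the freed alcohols in the same flask while leaving the tert-butyldimethylsilyl ether, so the 6α-hydroxy lactone, which could pass its acyl group back to the C6 oxygen, never accumulates.

Step 13
Reactants: 18 diketo lactone
Product: 19 2β-acetoxy-6-oxo-13-(tert-butyldimethylsilyloxy)kaur-16-en-19,20-olide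
Conditions: Zn, CH2Br2, TiCl4 (preformed reagent), THF–CH2Cl2, 0 °C → rt
Reagents that add atoms: dibromomethane, BrCBr
Why: Lombardo methylenation is non-basic and should take the strained bridged cyclopentanone at C16 in preference to the C6 ketone (flanked by the C5 methine and neopentyl C7 and peri to C4), the lactone and the acetate, without epimerising C5.

Step 14
Reactants: 19 6-ketone; 20 4-acetamidobenzenesulfonyl azide
Product: 22 2β-acetoxy-7-diazo-6-oxo-13-(tert-butyldimethylsilyloxy)kaur-16-en-19,20-olide, via trifluoroacetyl ketone 21 (not isolated)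
Conditions: LiN(SiMe3)2 (1.1 equiv), THF, −78 °C; CF3CO2CH2CF3, −78 °C; 5% aq. HCl work-up, 0 °C; then 20, Et3N, H2O (1 equiv), MeCN, rt
Reagents that add atoms: 4-acetamidobenzenesulfonyl azide 20, CC(=O)Nc1ccc(cc1)S(=O)(=O)N=[N+]=[N-] (the two diazo nitrogens); 2,2,2-trifluoroethyl trifluoroacetate, O=C(OCC(F)(F)F)C(F)(F)F (its CF3CO group is in 21 only)
Why: Kinetic enolisation of the ketone (far more acidic than the C2 acetate, so one equivalent of amide base leaves the ester alone) toward the C7 methylene, C-trifluoroacetylation and deacylative diazo transfer (Regitz type) place the diazo group on the only carbon that can carry it, since C5 has a single hydrogen and C8 is quaternary.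

Step 15
Reactants: 22 ring B α-diazo ketone
Product: 25 2β-hydroxy-13-(tert-butyldimethylsilyloxy)gibberell-16-en-19,20-olid-7-oic acid methyl ester, via ketene 23 (not isolated), via 6α-ester 24 (not isolated)
Conditions: hν (medium-pressure Hg lamp, Pyrex, λ > 300 nm), MeOH, 0 °C; then NaOMe (0.3 equiv), MeOH, 60 °C; AcOH quench
Reagents that add atoms: methanol, CO
Why: Excitation of the diazo ketone, held s-Z by the ring, expels N2 while C5 shifts from the carbonyl carbon to the diazo carbon (Wolff rearrangement), giving ketene 23 in which the old C7 is the new ring carbon C6 and the old C6 is the exocyclic C7, and methanol adds to give the ester. The closest known reaction type is the photochemical Wolff ring contraction of cyclic α-diazo ketones to five-membered rings with an exocyclic ester. Ring B (C5, C6, C8, C9, C10) is formed by contraction and not by cyclisation: the C5–C6 bond arises by a suprafacial 1,2-alkyl shift with retention at C5, so the trans A/B fusion is kept. C6 is the only new stereocentre: protonation of the ester enol from the more open β face should give mainly the 6α-ester 24, and methoxide in the same methanol equilibrates it through the ester enolate to the 6β-ester, trans to C4 on C5 and away from C14, C19 and C20 on the α face. The step needs rearrangement to win over other carbene pathways, which the substrate secures through quaternary C8 (no 1,2-hydrogen shift possible) and the single possible diazo site; the methoxide also removes the C2 acetate, and any opened δ-lactone closes again on acidification.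

Step 16
Reactants: 25 silyl ether methyl ester
Product: 26 2β,13-dihydroxygibberell-16-en-19,20-olid-7-oic acid methyl ester
Conditions: Bu4NF, THF, 50 °C; aq. work-up at pH 3
Reagents that add atoms: none
Why: Fluoride-driven desilylation cleaves the tertiary silyl ether under non-acidic conditions, which avoids Wagner–Meerwein rearrangement of the 13-hydroxy-16-ene, and the brief acidic work-up re-closes any lactone opened by adventitious hydroxide.

Step 17
Reactants: 26 dihydroxy lactone methyl ester
Product: 27 2β,13-dihydroxygibberell-16-en-19,20-olid-7-oic acid (the target gibberellin)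
Conditions: LiSPr, HMPA, rt; then 1 M HCl
Reagents that add atoms: none
Why: SN2 demethylation by thiolate attacks the methyl carbon of the hindered C7 ester and leaves the lactone, whose alkyl carbon C20 is neopentyl, so acidification gives the acid without touching C6 or the δ-lactone.

**Compound list**
1 | steviol | C=C1C[C@]23C[C@@]1(O)CC[C@H]2[C@]1(C)CCC[C@@](C)(C(=O)O)[C@H]1CC3 | starting material
2 | steviol 16,17-ozonide (spiro 1,2,4-trioxolane at C16) | C1OOC2(O1)C[C@]34C[C@@]2(O)CC[C@H]3[C@]2(C)CCC[C@@](C)(C(=O)O)[C@H]2CC4 | intermediate (not isolated)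
3 | 13-hydroxy-16-oxo-17-norkauran-19-oic acid | O=C1C[C@]23C[C@@]1(O)CC[C@H]2[C@]1(C)CCC[C@@](C)(C(=O)O)[C@H]1CC3 | intermediate
4 | 13-O-silyl ether silyl ester of 3 | O=C1C[C@]23C[C@@]1(O[Si](C)(C)C(C)(C)C)CC[C@H]2[C@]1(C)CCC[C@@](C)(C(=O)O[Si](C)(C)C(C)(C)C)[C@H]1CC3 | intermediate (not isolated)
5 | 13-(tert-butyldimethylsilyloxy)-16-oxo-17-norkauran-19-oic acid | O=C1C[C@]23C[C@@]1(O[Si](C)(C)C(C)(C)C)CC[C@H]2[C@]1(C)CCC[C@@](C)(C(=O)O)[C@H]1CC3 | intermediate
6 | 13-(tert-butyldimethylsilyloxy)-16-oxo-17-norkaur-2-en-19-oic acid | O=C1C[C@]23C[C@@]1(O[Si](C)(C)C(C)(C)C)CC[C@H]2[C@]1(C)CC=C[C@@](C)(C(=O)O)[C@H]1CC3 | intermediate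
7 | benzyl ester of 6 | O=C1C[C@]23C[C@@]1(O[Si](C)(C)C(C)(C)C)CC[C@H]2[C@]1(C)CC=C[C@@](C)(C(=O)OCc4ccccc4)[C@H]1CC3 | intermediate
8 | C2β alkylborane with C16 O-boryl group (drawn as RBH2 and ROBH2) | BOC1C[C@]23C[C@@]1(O[Si](C)(C)C(C)(C)C)CC[C@H]2[C@]1(C)C[C@H](B)C[C@@](C)(C(=O)OCc4ccccc4)[C@H]1CC3 | intermediate (not isolated)
9 | benzyl 2β,16ξ-dihydroxy-13-(tert-butyldimethylsilyloxy)-17-norkauran-19-oate | OC1C[C@]23C[C@@]1(O[Si](C)(C)C(C)(C)C)CC[C@H]2[C@]1(C)C[C@H](O)C[C@@](C)(C(=O)OCc4ccccc4)[C@H]1CC3 | intermediate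
10 | benzyl 2β,16ξ-diacetoxy-13-(tert-butyldimethylsilyloxy)-17-norkauran-19-oate | CC(=O)OC1C[C@]23C[C@@]1(O[Si](C)(C)C(C)(C)C)CC[C@H]2[C@]1(C)C[C@H](OC(C)=O)C[C@@](C)(C(=O)OCc4ccccc4)[C@H]1CC3 | intermediate
11 | 2β,16ξ-diacetoxy-13-(tert-butyldimethylsilyloxy)-17-norkauran-19-oic acid | CC(=O)OC1C[C@]23C[C@@]1(O[Si](C)(C)C(C)(C)C)CC[C@H]2[C@]1(C)C[C@H](OC(C)=O)C[C@@](C)(C(=O)O)[C@H]1CC3 | intermediate
12 | 2β,16ξ-diacetoxy-13-(tert-butyldimethylsilyloxy)-17-norkauran-19,6α-olide | CC(=O)OC1C[C@]23C[C@@]1(O[Si](C)(C)C(C)(C)C)CC[C@H]2[C@]1(C)C[C@H](OC(C)=O)C[C@@](C)(C(=O)O4)[C@H]1[C@@H]4C3 | intermediate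
13 | 2β,6α,16ξ-trihydroxy-13-(tert-butyldimethylsilyloxy)-17-norkauran-19-amide | OC1C[C@]23C[C@@]1(O[Si](C)(C)C(C)(C)C)CC[C@H]2[C@]1(C)C[C@H](O)C[C@@](C)(C(N)=O)[C@H]1[C@@H](O)C3 | intermediate
14 | 2β-acetate of 13 | OC1C[C@]23C[C@@]1(O[Si](C)(C)C(C)(C)C)CC[C@H]2[C@]1(C)C[C@H](OC(C)=O)C[C@@](C)(C(N)=O)[C@H]1[C@@H](O)C3 | intermediate (not isolated)
15 | 2β-acetoxy-6α,16ξ-bis(triethylsilyloxy)-13-(tert-butyldimethylsilyloxy)-17-norkauran-19-amide | CC[Si](CC)(CC)OC1C[C@]23C[C@@]1(O[Si](C)(C)C(C)(C)C)CC[C@H]2[C@]1(C)C[C@H](OC(C)=O)C[C@@](C)(C(N)=O)[C@H]1[C@@H](O[Si](CC)(CC)CC)C3 | intermediate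
16 | 19,20-iminolactone (cyclic imidate) of 15 | CC[Si](CC)(CC)OC1C[C@]23C[C@@]1(O[Si](C)(C)C(C)(C)C)CC[C@H]2[C@]12COC(=N)[C@](C)(C[C@@H](OC(C)=O)C1)[C@H]2[C@@H](O[Si](CC)(CC)CC)C3 | intermediate (not isolated)
17 | 2β-acetoxy-6α,16ξ-bis(triethylsilyloxy)-13-(tert-butyldimethylsilyloxy)-17-norkauran-19,20-olide | CC[Si](CC)(CC)OC1C[C@]23C[C@@]1(O[Si](C)(C)C(C)(C)C)CC[C@H]2[C@]12COC(=O)[C@](C)(C[C@@H](OC(C)=O)C1)[C@H]2[C@@H](O[Si](CC)(CC)CC)C3 | intermediate
18 | 2β-acetoxy-6,16-dioxo-13-(tert-butyldimethylsilyloxy)-17-norkauran-19,20-olide | O=C1C[C@]23C[C@@]1(O[Si](C)(C)C(C)(C)C)CC[C@H]2[C@]12COC(=O)[C@](C)(C[C@@H](OC(C)=O)C1)[C@H]2C(=O)C3 | intermediate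
19 | 2β-acetoxy-6-oxo-13-(tert-butyldimethylsilyloxy)kaur-16-en-19,20-olide | C=C1C[C@]23C[C@@]1(O[Si](C)(C)C(C)(C)C)CC[C@H]2[C@]12COC(=O)[C@](C)(C[C@@H](OC(C)=O)C1)[C@H]2C(=O)C3 | intermediate
20 | 4-acetamidobenzenesulfonyl azide | CC(=O)Nc1ccc(cc1)S(=O)(=O)N=[N+]=[N-] | starting material
21 | 7-trifluoroacetyl derivative of 19 | C=C1C[C@]23C[C@@]1(O[Si](C)(C)C(C)(C)C)CC[C@H]2[C@]12COC(=O)[C@](C)(C[C@@H](OC(C)=O)C1)[C@H]2C(=O)C3C(=O)C(F)(F)F | intermediate (not isolated)
22 | 2β-acetoxy-7-diazo-6-oxo-13-(tert-butyldimethylsilyloxy)kaur-16-en-19,20-olide | C=C1C[C@]23C[C@@]1(O[Si](C)(C)C(C)(C)C)CC[C@H]2[C@]12COC(=O)[C@](C)(C[C@@H](OC(C)=O)C1)[C@H]2C(=O)C3=[N+]=[N-] | intermediate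
23 | ring-contracted ketene (gibberellane C6=C7=O) | C=C1C[C@]23C[C@@]1(O[Si](C)(C)C(C)(C)C)CC[C@H]2[C@]12COC(=O)[C@](C)(C[C@@H](OC(C)=O)C1)[C@H]2C3=C=O | intermediate (not isolated)
24 | 2β-acetoxy-13-(tert-butyldimethylsilyloxy)-6-epi-gibberell-16-en-19,20-olid-7-oic acid methyl ester (6α-ester) | C=C1C[C@]23C[C@@]1(O[Si](C)(C)C(C)(C)C)CC[C@H]2[C@]12COC(=O)[C@](C)(C[C@@H](OC(C)=O)C1)[C@H]2[C@H]3C(=O)OC | intermediate (not isolated)
25 | 2β-hydroxy-13-(tert-butyldimethylsilyloxy)gibberell-16-en-19,20-olid-7-oic acid methyl ester | C=C1C[C@]23C[C@@]1(O[Si](C)(C)C(C)(C)C)CC[C@H]2[C@]12COC(=O)[C@](C)(C[C@@H](O)C1)[C@H]2[C@@H]3C(=O)OC | intermediate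
26 | 2β,13-dihydroxygibberell-16-en-19,20-olid-7-oic acid methyl ester | C=C1C[C@]23C[C@@]1(O)CC[C@H]2[C@]12COC(=O)[C@](C)(C[C@@H](O)C1)[C@H]2[C@@H]3C(=O)OC | intermediate
27 | 2β,13-dihydroxygibberell-16-en-19,20-olid-7-oic acid (the target gibberellin) | C=C1C[C@]23C[C@@]1(O)CC[C@H]2[C@]12COC(=O)[C@](C)(C[C@@H](O)C1)[C@H]2[C@@H]3C(=O)O | target

**Step count and risks**

Total step count: 17. Longest linear sequence: 17 steps from steviol.

Steps most likely to fail:

1. Step 3. Palladation of the C3 methylene of a neopentyl, axial carboxylic acid may be too slow to turn over, so that reversible palladation of the C18 methyl group and loss of the silyl ether in the hot fluorinated alcohol take over. Fallback, from 5 back to 11: the directing acid is switched off as the methyl ester F1 (Me3SiCHN2, MeOH–toluene). Non-directed iron-oxo methylene oxidation with Fe(S,S-CF3-PDP)(MeCN)2(SbF6)2, H2O2 and AcOH should then pick C2, the only methylene flanked by two CH2 groups and remote from the ketone, ester and silyloxy groups (the usual site in decalin A rings of this substitution type), giving the 2,16-diketo ester F2. LiSPr in HMPA cleaves the methyl ester to the diketo acid F3. Li in NH3 on the carboxylate reduces both ketones under thermodynamic control to the diol acid F4, with the equatorial 2β-hydroxyl; the bridgehead C13–O bond lies close to the plane of the C16 carbonyl, so the ketyl should not expel the silyloxy group. Ac2O, pyridine and DMAP then give 11, so steps 3–7 are replaced.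

2. Step 11. The 1,6-hydrogen shift from a primary C–H through a seven-membered transition state may be slow, so that Hofmann-type rearrangement of the N-iodoamide or ring closure through nitrogen competes. Fallback, from 14 (isolated after the acetylation stage of step 10) back to 18: the relay atom is changed to the 6α-oxygen. Et3SiCl and imidazole silylate the less hindered C16 hydroxyl to give the 6α-hydroxy amide F7. PhI(OAc)2, I2 and light form the hypoiodite, whose alkoxy radical takes hydrogen from C20 by the classical 1,5-shift between 1,3-diaxial groups, and the iodide closes to the 6α,20-ether F8. Methyl(trifluoromethyl)dioxirane oxidises the ether methine C6–H to the hemiketal, which opens to the 6-keto 20-hydroxy amide F9. Pyridinium tosylate in hot toluene lets the primary C20 hydroxyl attack the neighbouring axial amide with loss of ammonia, giving the keto lactone F10. IBX in DMSO, as in step 12, then gives 18.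

3. Step 8. The oxidant may be consumed at undirected methylene groups of rings B and C, or conversion may stall, before the carboxylate-bound iron-oxo reaches C6α–H. Fallback, from 11 back to 12: the metal-oxo is replaced by a nitrogen-radical relay. (COCl)2 then NH3 give the primary amide F5. PhI(OAc)2, I2 and light generate the amidyl radical, which abstracts the syn-axial C6α–H through a six-membered transition state, and the iodide closes through oxygen to the five-membered iminolactone F6. Aqueous work-up at pH 5 hydrolyses it to 12.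

Further compounds
F1 | step 3 | methyl 13-(tert-butyldimethylsilyloxy)-16-oxo-17-norkauran-19-oate | O=C1C[C@]23C[C@@]1(O[Si](C)(C)C(C)(C)C)CC[C@H]2[C@]1(C)CCC[C@@](C)(C(=O)OC)[C@H]1CC3
F2 | step 3 | methyl 2,16-dioxo-13-(tert-butyldimethylsilyloxy)-17-norkauran-19-oate | O=C1C[C@]23C[C@@]1(O[Si](C)(C)C(C)(C)C)CC[C@H]2[C@]1(C)CC(=O)C[C@@](C)(C(=O)OC)[C@H]1CC3
F3 | step 3 | 2,16-dioxo-13-(tert-butyldimethylsilyloxy)-17-norkauran-19-oic acid | O=C1C[C@]23C[C@@]1(O[Si](C)(C)C(C)(C)C)CC[C@H]2[C@]1(C)CC(=O)C[C@@](C)(C(=O)O)[C@H]1CC3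
F4 | step 3 | 2β,16ξ-dihydroxy-13-(tert-butyldimethylsilyloxy)-17-norkauran-19-oic acid | OC1C[C@]23C[C@@]1(O[Si](C)(C)C(C)(C)C)CC[C@H]2[C@]1(C)C[C@H](O)C[C@@](C)(C(=O)O)[C@H]1CC3
F5 | step 8 | 2β,16ξ-diacetoxy-13-(tert-butyldimethylsilyloxy)-17-norkauran-19-amide | CC(=O)OC1C[C@]23C[C@@]1(O[Si](C)(C)C(C)(C)C)CC[C@H]2[C@]1(C)C[C@H](OC(C)=O)C[C@@](C)(C(N)=O)[C@H]1CC3
F6 | step 8 | 19,6α-iminolactone of F5 | CC(=O)OC1C[C@]23C[C@@]1(O[Si](C)(C)C(C)(C)C)CC[C@H]2[C@]1(C)C[C@H](OC(C)=O)C[C@@](C)(C(=N)O4)[C@H]1[C@@H]4C3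
F7 | step 11 | 2β-acetoxy-6α-hydroxy-16ξ-(triethylsilyloxy)-13-(tert-butyldimethylsilyloxy)-17-norkauran-19-amide | CC[Si](CC)(CC)OC1C[C@]23C[C@@]1(O[Si](C)(C)C(C)(C)C)CC[C@H]2[C@]1(C)C[C@H](OC(C)=O)C[C@@](C)(C(N)=O)[C@H]1[C@@H](O)C3
F8 | step 11 | 2β-acetoxy-6α,20-epoxy-16ξ-(triethylsilyloxy)-13-(tert-butyldimethylsilyloxy)-17-norkauran-19-amide | CC[Si](CC)(CC)OC1C[C@]23C[C@@]1(O[Si](C)(C)C(C)(C)C)CC[C@H]2[C@]1(CO4)C[C@H](OC(C)=O)C[C@@](C)(C(N)=O)[C@H]1[C@@H]4C3
F9 | step 11 | 2β-acetoxy-20-hydroxy-6-oxo-16ξ-(triethylsilyloxy)-13-(tert-butyldimethylsilyloxy)-17-norkauran-19-amide | CC[Si](CC)(CC)OC1C[C@]23C[C@@]1(O[Si](C)(C)C(C)(C)C)CC[C@H]2[C@]1(CO)C[C@H](OC(C)=O)C[C@@](C)(C(N)=O)[C@H]1C(=O)C3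
F10 | step 11 | 2β-acetoxy-6-oxo-16ξ-(triethylsilyloxy)-13-(tert-butyldimethylsilyloxy)-17-norkauran-19,20-olide | CC[Si](CC)(CC)OC1C[C@]23C[C@@]1(O[Si](C)(C)C(C)(C)C)CC[C@H]2[C@]12COC(=O)[C@](C)(C[C@@H](OC(C)=O)C1)[C@H]2C(=O)C3
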